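**Retrosynthetic overview**
- No ring is built. The oxazole is bought intact, and the only ring event is the opening of a pyridine: 3-picoline N-sulfonate plus Bu3SnLi gives a (2E,4E)-stannyl dienal that becomes C15–C19 with both alkene geometries set.
- C19–C20 and the C20 methyl: two selective cross-couplings (Stille, then Negishi) on the gem-dibromoalkene made from 2-methyloxazole-4-carbaldehyde give the C15–C21 trienal.
- C14–C15: an Evans syn aldol sets C14 and C15; the adduct is turned into a silyloxymethyl-protected methyl ketone (C12–C21).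
- C5–C6: a Brown (Z)-crotylboration sets C5 and C6; a Wittig reaction adds C1–C2 and a Heck coupling (C8–C9) gives the C1–C11 dienal.
- C11–C12: a 1,5-anti boron aldol joins the halves and sets C11; a Narasaka–Prasad reduction sets C13; fluoride and hydroxide release the tetrahydroxy acid.

Assumption: every compound marked "starting material" in the compound list and all reagents are taken as commercially available.

**Route**

Step 1
Reactants: 1 3-methylpyridine (3-picoline)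
Product: 2 3-methylpyridinium-1-sulfonate
Conditions: ClSO3H (1 equiv per 2 equiv of 1), CH2Cl2, 0 °C; filter, wash, dry
Reagents that add atoms: chlorosulfonic acid, O=S(=O)(O)Cl
Why: N-sulfonation of the pyridine nitrogen (classical preparation of a pyridinium-1-sulfonate) gives the activated salt that a nucleophile can open; no stereocentre is involved.

Step 2
Reactants: 2 3-methylpyridinium-1-sulfonate
Product: 6 (2E,4E)-2-methyl-5-(tributylstannyl)penta-2,4-dienal, via dihydropyridine adduct 3 (not isolated), via azatriene sulfamate 4 (not isolated), via (2Z)-dienal 5 (not isolated)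
Conditions: Bu3SnLi (from Bu3SnH, LiN(iPr)2), THF, −78 → −20 °C; H2O (pH 7); then DABCO (10 mol %), CH2Cl2, rt
Reagents that add atoms: tributylstannyllithium, [Li][Sn](CCCC)(CCCC)CCCC; water, O
Why: Zincke-type ring opening, known for the parent pyridinium-1-sulfonate and extended here to the 3-methyl salt: the bulky stannyl anion adds at C6 (the α-carbon remote from the methyl group), the 1,2-dihydropyridine opens by 6π-electrocyclic ring opening with the tin group rotating outward (4E), hydrolysis of the N-sulfonyl imine gives the 2Z-dienal, and amine-catalysed addition–elimination equilibrates it to the more stable 2E isomer.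

Step 3
Reactants: 7 2-methyl-1,3-oxazole-4-carbaldehyde
Product: 8 4-(2,2-dibromoethenyl)-2-methyl-1,3-oxazole
Conditions: CBr4, PPh3, CH2Cl2, 0 °C
Reagents that add atoms: carbon tetrabromide, BrC(Br)(Br)Br
Why: Ramirez (Corey–Fuchs) dibromo-olefination of a non-enolisable heteroaryl aldehyde; no stereo-element is created.

Step 4
Reactants: 6 (2E,4E)-2-methyl-5-(tributylstannyl)penta-2,4-dienal; 8 4-(2,2-dibromoethenyl)-2-methyl-1,3-oxazole
Product: 9 (2E,4E,6Z)-6-bromo-2-methyl-7-(2-methyl-1,3-oxazol-4-yl)hepta-2,4,6-trienal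
Conditions: Pd2(dba)3 (2.5 mol %), P(2-furyl)3 (15 mol %), toluene, 90 °C
Reagents that add atoms: none
Why: Stille coupling in which zerovalent palladium inserts faster into the less hindered C–Br bond trans to the oxazolyl group, so the dienyl chain enters trans to the ring and the remaining bromine stays cis (6Z); the stannane geometry is retained.

Step 5
Reactants: 9 (2E,4E,6Z)-6-bromo-2-methyl-7-(2-methyl-1,3-oxazol-4-yl)hepta-2,4,6-trienal
Product: 10 (2E,4E,6E)-2,6-dimethyl-7-(2-methyl-1,3-oxazol-4-yl)hepta-2,4,6-trienal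
Conditions: MeZnCl, Pd[P(t-Bu)3]2 (5 mol %), THF, 0 °C → rt
Reagents that add atoms: methylzinc chloride, C[Zn]Cl
Why: Negishi coupling replaces the remaining bromine by methyl with retention of geometry, giving the E-trisubstituted C20=C21 alkene; MeZnCl does not add to the conjugated aldehyde under these conditions.

Step 6
Reactants: 10 (2E,4E,6E)-2,6-dimethyl-7-(2-methyl-1,3-oxazol-4-yl)hepta-2,4,6-trienal; 11 (4R)-4-benzyl-3-propanoyl-1,3-oxazolidin-2-one
Product: 14 (4R)-4-benzyl-3-[(2R,3R,4E,6E,8E)-3-hydroxy-2,4,8-trimethyl-9-(2-methyl-1,3-oxazol-4-yl)nona-4,6,8-trienoyl]-1,3-oxazolidin-2-one, via boron enolate 12 (not isolated), via boron aldolate 13 (not isolated)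
Conditions: Bu2BOTf, iPr2NEt, CH2Cl2, −78 → 0 °C; then 10, −78 → 0 °C; pH 7 buffer, MeOH, H2O2, 0 °C
Reagents that add atoms: none
Why: Evans syn aldol: the Z-boron enolate reacts through a Zimmerman–Traxler chair on the face left open by the (R)-benzyl auxiliary, giving the (2R,3R) syn adduct that sets C14 and C15 of the target.

Step 7
Reactants: 14 Evans aldol imide
Product: 15 (2R,3R,4E,6E,8E)-3-hydroxy-N-methoxy-N,2,4,8-tetramethyl-9-(2-methyl-1,3-oxazol-4-yl)nona-4,6,8-trienamide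
Conditions: MeNHOMe·HCl, AlMe3, CH2Cl2, −20 → 0 °C; aqueous work-up
Reagents that add atoms: N,O-dimethylhydroxylamine hydrochloride, CNOC.Cl
Why: Weinreb transamidation by the aluminium amide, which the free 3-hydroxyl directs to the exocyclic carbonyl, releases the auxiliary without touching C14 or C15.

Step 8
Reactants: 15 hydroxy Weinreb amide
Product: 16 (2R,3R,4E,6E,8E)-N-methoxy-N,2,4,8-tetramethyl-9-(2-methyl-1,3-oxazol-4-yl)-3-{[tri(propan-2-yl)silyl]oxymethoxy}nona-4,6,8-trienamide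
Conditions: (i-Pr)3SiOCH2Cl, iPr2NEt, Bu4NI (cat.), ClCH2CH2Cl, 50 °C
Reagents that add atoms: (triisopropylsiloxy)methyl chloride, ClCO[Si](C(C)C)(C(C)C)C(C)C
Why: O-alkylation with an alkoxymethyl chloride gives an acetal-type ether that can direct the later aldol like an alkyl ether yet is removed by fluoride; the stereocentres are untouched.

Step 9
Reactants: 16 silyloxymethyl-protected Weinreb amide
Product: 18 (3R,4R,5E,7E,9E)-3,5,9-trimethyl-10-(2-methyl-1,3-oxazol-4-yl)-4-{[tri(propan-2-yl)silyl]oxymethoxy}deca-5,7,9-trien-2-one, via magnesium hemiaminal 17 (not isolated)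
Conditions: MeMgBr, THF, −20 → 0 °C; aq. NH4Cl
Reagents that add atoms: methylmagnesium bromide, C[Mg]Br
Why: Weinreb ketone synthesis: the chelated tetrahedral adduct survives until work-up, so a single methyl is added and the α-stereocentre is not epimerised.

Step 10
Reactants: 19 3-[(tert-butyldimethylsilyl)oxy]propanal
Product: 21 (3R,4R)-1-[(tert-butyldimethylsilyl)oxy]-4-methylhex-5-en-3-ol, via borinate ester 20 (not isolated)
Conditions: (Z)-but-2-ene, n-BuLi, KOt-Bu, THF, −78 → −45 °C; (−)-Ipc2BOMe (Ipc = isopinocampheyl, from (+)-α-pinene), −78 °C; BF3·OEt2; then 19, −78 °C; NaOH, H2O2, 0 °C → rt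
Reagents that add atoms: (Z)-but-2-ene, C/C=C\C
Why: Brown crotylboration through a closed chair transition state: the (Z)-crotyl geometry gives the syn relationship and the (+)-α-pinene-derived ligands direct attack to the Si face of the aldehyde, setting C5 (R) and C6 (R) of the target.

Step 11
Reactants: 21 (3R,4R)-1-[(tert-butyldimethylsilyl)oxy]-4-methylhex-5-en-3-ol
Product: 22 (3R,4R)-4-methylhex-5-ene-1,3-diol
Conditions: camphorsulfonic acid (10 mol %), MeOH, 0 °C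
Reagents that add atoms: none
Why: Acid-catalysed methanolysis of the primary silyl ether; the stereocentres are not involved.

Step 12
Reactants: 22 (3R,4R)-4-methylhex-5-ene-1,3-diol
Product: 24 methyl (2E,5R,6R)-5-hydroxy-6-methylocta-2,7-dienoate, via hydroxy aldehyde 23 (not isolated)
Conditions: TEMPO (10 mol %), PhI(OAc)2, CH2Cl2, rt; then Ph3P=CHCO2Me, rt
Reagents that add atoms: methyl (triphenylphosphoranylidene)acetate, COC(=O)C=P(c1ccccc1)(c1ccccc1)c1ccccc1
Why: The oxoammonium oxidation takes the primary alcohol in preference to the secondary one, and the β-hydroxy aldehyde is trapped in the same flask by the stabilised ylide (Wittig reaction), which gives the E-enoate.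

Step 13
Reactants: 24 methyl (2E,5R,6R)-5-hydroxy-6-methylocta-2,7-dienoate
Product: 25 methyl (2E,5R,6R)-6-methyl-5-[(triethylsilyl)oxy]octa-2,7-dienoate
Conditions: Et3SiCl, imidazole, CH2Cl2, 0 °C → rt
Reagents that add atoms: chlorotriethylsilane, CC[Si](Cl)(CC)CC
Why: Silylation masks the C5 hydroxyl for the boron aldol; the group leaves with fluoride in the last step.

Step 14
Reactants: 25 methyl (2E,5R,6R)-6-methyl-5-[(triethylsilyl)oxy]octa-2,7-dienoate; 26 (2E)-3-iodo-2-methylprop-2-en-1-ol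
Product: 27 methyl (2E,5R,6R,7E,9E)-11-hydroxy-6,10-dimethyl-5-[(triethylsilyl)oxy]undeca-2,7,9-trienoate
Conditions: Pd(OAc)2 (10 mol %), Ag2CO3, DMF, 40 °C
Reagents that add atoms: none
Why: Heck reaction: the alkenylpalladium species adds syn across the terminal alkene (the most reactive one) and syn β-hydride elimination toward C8 gives the conjugated 7E,9E-diene with the iodide geometry retained; C6 is not touched.

Step 15
Reactants: 27 dienol
Product: 28 methyl (2E,5R,6R,7E,9E)-6,10-dimethyl-11-oxo-5-[(triethylsilyl)oxy]undeca-2,7,9-trienoate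
Conditions: MnO2, CH2Cl2, rt
Reagents that add atoms: none
Why: MnO2 oxidises only the allylic primary alcohol, giving the dienal without alkene isomerisation.

Step 16
Reactants: 18 protected methyl ketone; 28 dienal
Product: 31 methyl (2E,5R,6R,7E,9E,11R,14R,15R,16E,18E,20E)-11-hydroxy-6,10,14,16,20-pentamethyl-21-(2-methyl-1,3-oxazol-4-yl)-13-oxo-5-[(triethylsilyl)oxy]-15-{[tri(propan-2-yl)silyl]oxymethoxy}henicosa-2,7,9,16,18,20-hexaenoate, via boron enolate 29 (not isolated), via boron aldolate 30 (not isolated)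
Conditions: Bu2BOTf, iPr2NEt, Et2O, −78 °C; then 28, −78 → −40 °C; pH 7 buffer, MeOH, H2O2, 0 °C
Reagents that add atoms: none
Why: Boron aldol of a β-alkoxy methyl ketone with 1,5-anti induction: kinetic enolisation on the methyl side, then a boat transition state in which the C15 ether oxygen (acetal-type, as in the benzylidene acetals known to work) binds the formyl hydrogen, so the new C11 hydroxyl (R) forms anti to the C15 oxygen.

Step 17
Reactants: 31 aldol adduct
Product: 33 methyl (2E,5R,6R,7E,9E,11R,13S,14S,15R,16E,18E,20E)-11,13-dihydroxy-6,10,14,16,20-pentamethyl-21-(2-methyl-1,3-oxazol-4-yl)-5-[(triethylsilyl)oxy]-15-{[tri(propan-2-yl)silyl]oxymethoxy}henicosa-2,7,9,16,18,20-hexaenoate, via diethylboron chelate 32 (not isolated)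
Conditions: Et2BOMe, THF/MeOH (4:1), −78 °C; NaBH4, −78 °C; pH 7 buffer, H2O2, 0 °C
Reagents that add atoms: none
Why: Narasaka–Prasad reduction: the boron chelate of the β-hydroxy ketone takes a half-chair and hydride adds axially from outside, giving the 1,3-syn diol and so the 13S centre.

Step 18
Reactants: 33 protected diol ester
Product: 35 (2E,5R,6R,7E,9E,11R,13S,14S,15R,16E,18E,20E)-5,11,13,15-tetrahydroxy-6,10,14,16,20-pentamethyl-21-(2-methyl-1,3-oxazol-4-yl)henicosa-2,7,9,16,18,20-hexaenoic acid, via tetrahydroxy methyl ester 34 (not isolated)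
Conditions: Bu4NF, THF, 0 °C → rt; then LiOH, H2O/MeOH, rt; AcOH to pH 5
Reagents that add atoms: lithium hydroxide, [Li+].[OH-]
Why: Fluoride removes the triethylsilyl ether and the silyloxymethyl ether (the hemiacetal loses formaldehyde), and saponification frees the acid; all conditions are basic or near neutral, so the dienyl and trienyl carbinols do not ionise.

**Compound list**
1 | 3-methylpyridine (3-picoline) | Cc1cccnc1 | starting material
2 | 3-methylpyridinium-1-sulfonate | Cc1ccc[n+](c1)S(=O)(=O)[O-] | intermediate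
3 | lithium 5-methyl-2-(tributylstannyl)pyridine-1(2H)-sulfonate (racemic, not isolated) | [Li+].[O-]S(=O)(=O)N1C=C(C)C=CC1[Sn](CCCC)(CCCC)CCCC | intermediate
4 | lithium N-[(1E,2Z,4E)-2-methyl-5-(tributylstannyl)penta-2,4-dien-1-ylidene]sulfamate (not isolated) | [Li+].[O-]S(=O)(=O)/N=C/C(C)=C\C=C\[Sn](CCCC)(CCCC)CCCC | intermediate
5 | (2Z,4E)-2-methyl-5-(tributylstannyl)penta-2,4-dienal (not isolated) | O=C/C(C)=C\C=C\[Sn](CCCC)(CCCC)CCCC | intermediate
6 | (2E,4E)-2-methyl-5-(tributylstannyl)penta-2,4-dienal | O=C/C(C)=C/C=C/[Sn](CCCC)(CCCC)CCCC | intermediate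
7 | 2-methyl-1,3-oxazole-4-carbaldehyde | O=Cc1coc(C)n1 | starting material
8 | 4-(2,2-dibromoethenyl)-2-methyl-1,3-oxazole | BrC(Br)=Cc1coc(C)n1 | intermediate
9 | (2E,4E,6Z)-6-bromo-2-methyl-7-(2-methyl-1,3-oxazol-4-yl)hepta-2,4,6-trienal | O=C/C(C)=C/C=C/C(Br)=C/c1coc(C)n1 | intermediate
10 | (2E,4E,6E)-2,6-dimethyl-7-(2-methyl-1,3-oxazol-4-yl)hepta-2,4,6-trienal | O=C/C(C)=C/C=C/C(C)=C/c1coc(C)n1 | intermediate
11 | (4R)-4-benzyl-3-propanoyl-1,3-oxazolidin-2-one | CCC(=O)N1C(=O)OC[C@H]1Cc1ccccc1 | starting material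
12 | (4R)-4-benzyl-3-[(1Z)-1-(dibutylboranyloxy)prop-1-en-1-yl]-1,3-oxazolidin-2-one (not isolated) | C/C=C(\OB(CCCC)CCCC)N1C(=O)OC[C@H]1Cc1ccccc1 | intermediate
13 | (4R)-4-benzyl-3-[(2R,3R,4E,6E,8E)-3-(dibutylboranyloxy)-2,4,8-trimethyl-9-(2-methyl-1,3-oxazol-4-yl)nona-4,6,8-trienoyl]-1,3-oxazolidin-2-one (not isolated) | CC(/C=C/C=C(\C)[C@H](OB(CCCC)CCCC)[C@@H](C)C(=O)N1C(=O)OC[C@H]1Cc1ccccc1)=C\c1coc(C)n1 | intermediate
14 | (4R)-4-benzyl-3-[(2R,3R,4E,6E,8E)-3-hydroxy-2,4,8-trimethyl-9-(2-methyl-1,3-oxazol-4-yl)nona-4,6,8-trienoyl]-1,3-oxazolidin-2-one | CC(/C=C/C=C(\C)[C@H](O)[C@@H](C)C(=O)N1C(=O)OC[C@H]1Cc1ccccc1)=C\c1coc(C)n1 | intermediate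
15 | (2R,3R,4E,6E,8E)-3-hydroxy-N-methoxy-N,2,4,8-tetramethyl-9-(2-methyl-1,3-oxazol-4-yl)nona-4,6,8-trienamide | CC(/C=C/C=C(\C)[C@H](O)[C@@H](C)C(=O)N(C)OC)=C\c1coc(C)n1 | intermediate
16 | (2R,3R,4E,6E,8E)-N-methoxy-N,2,4,8-tetramethyl-9-(2-methyl-1,3-oxazol-4-yl)-3-{[tri(propan-2-yl)silyl]oxymethoxy}nona-4,6,8-trienamide | CC(/C=C/C=C(\C)[C@H](OCO[Si](C(C)C)(C(C)C)C(C)C)[C@@H](C)C(=O)N(C)OC)=C\c1coc(C)n1 | intermediate
17 | bromomagnesium (3R,4R,5E,7E,9E)-2-[methoxy(methyl)amino]-3,5,9-trimethyl-10-(2-methyl-1,3-oxazol-4-yl)-4-{[tri(propan-2-yl)silyl]oxymethoxy}deca-5,7,9-trien-2-olate (not isolated) | CC(/C=C/C=C(\C)[C@H](OCO[Si](C(C)C)(C(C)C)C(C)C)[C@@H](C)C(C)(O[Mg]Br)N(C)OC)=C\c1coc(C)n1 | intermediate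
18 | (3R,4R,5E,7E,9E)-3,5,9-trimethyl-10-(2-methyl-1,3-oxazol-4-yl)-4-{[tri(propan-2-yl)silyl]oxymethoxy}deca-5,7,9-trien-2-one | CC(/C=C/C=C(\C)[C@H](OCO[Si](C(C)C)(C(C)C)C(C)C)[C@@H](C)C(C)=O)=C\c1coc(C)n1 | intermediate
19 | 3-[(tert-butyldimethylsilyl)oxy]propanal | O=CCCO[Si](C)(C)C(C)(C)C | starting material
20 | (3R,4R)-1-[(tert-butyldimethylsilyl)oxy]-4-methylhex-5-en-3-yl bis(isopinocampheyl)borinate (not isolated) | C=C[C@@H](C)[C@H](OB([C@@H]1C[C@@H]2C[C@H]([C@H]1C)C2(C)C)[C@@H]1C[C@@H]2C[C@H]([C@H]1C)C2(C)C)CCO[Si](C)(C)C(C)(C)C | intermediate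
21 | (3R,4R)-1-[(tert-butyldimethylsilyl)oxy]-4-methylhex-5-en-3-ol | C=C[C@@H](C)[C@H](O)CCO[Si](C)(C)C(C)(C)C | intermediate
22 | (3R,4R)-4-methylhex-5-ene-1,3-diol | C=C[C@@H](C)[C@H](O)CCO | intermediate
23 | (3R,4R)-3-hydroxy-4-methylhex-5-enal (not isolated) | C=C[C@@H](C)[C@H](O)CC=O | intermediate
24 | methyl (2E,5R,6R)-5-hydroxy-6-methylocta-2,7-dienoate | C=C[C@@H](C)[C@H](O)C/C=C/C(=O)OC | intermediate
25 | methyl (2E,5R,6R)-6-methyl-5-[(triethylsilyl)oxy]octa-2,7-dienoate | C=C[C@@H](C)[C@H](O[Si](CC)(CC)CC)C/C=C/C(=O)OC | intermediate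
26 | (2E)-3-iodo-2-methylprop-2-en-1-ol | OC/C(C)=C/I | starting material
27 | methyl (2E,5R,6R,7E,9E)-11-hydroxy-6,10-dimethyl-5-[(triethylsilyl)oxy]undeca-2,7,9-trienoate | OC/C(C)=C/C=C/[C@@H](C)[C@H](O[Si](CC)(CC)CC)C/C=C/C(=O)OC | intermediate
28 | methyl (2E,5R,6R,7E,9E)-6,10-dimethyl-11-oxo-5-[(triethylsilyl)oxy]undeca-2,7,9-trienoate | O=C/C(C)=C/C=C/[C@@H](C)[C@H](O[Si](CC)(CC)CC)C/C=C/C(=O)OC | intermediate
29 | dibutylboron enolate of 18, (3R,4R,5E,7E,9E)-2-(dibutylboranyloxy)-3,5,9-trimethyl-10-(2-methyl-1,3-oxazol-4-yl)-4-{[tri(propan-2-yl)silyl]oxymethoxy}deca-1,5,7,9-tetraene (not isolated) | CC(/C=C/C=C(\C)[C@H](OCO[Si](C(C)C)(C(C)C)C(C)C)[C@@H](C)C(=C)OB(CCCC)CCCC)=C\c1coc(C)n1 | intermediate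
30 | methyl (2E,5R,6R,7E,9E,11R,14R,15R,16E,18E,20E)-11-(dibutylboranyloxy)-6,10,14,16,20-pentamethyl-21-(2-methyl-1,3-oxazol-4-yl)-13-oxo-5-[(triethylsilyl)oxy]-15-{[tri(propan-2-yl)silyl]oxymethoxy}henicosa-2,7,9,16,18,20-hexaenoate (not isolated) | CC(/C=C/C=C(\C)[C@H](OCO[Si](C(C)C)(C(C)C)C(C)C)[C@@H](C)C(=O)C[C@@H](OB(CCCC)CCCC)/C(C)=C/C=C/[C@@H](C)[C@H](O[Si](CC)(CC)CC)C/C=C/C(=O)OC)=C\c1coc(C)n1 | intermediate
31 | methyl (2E,5R,6R,7E,9E,11R,14R,15R,16E,18E,20E)-11-hydroxy-6,10,14,16,20-pentamethyl-21-(2-methyl-1,3-oxazol-4-yl)-13-oxo-5-[(triethylsilyl)oxy]-15-{[tri(propan-2-yl)silyl]oxymethoxy}henicosa-2,7,9,16,18,20-hexaenoate | CC(/C=C/C=C(\C)[C@H](OCO[Si](C(C)C)(C(C)C)C(C)C)[C@@H](C)C(=O)C[C@@H](O)/C(C)=C/C=C/[C@@H](C)[C@H](O[Si](CC)(CC)CC)C/C=C/C(=O)OC)=C\c1coc(C)n1 | intermediate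
32 | diethylboron chelate of 31, methyl (2E,5R,6R,7E,9E,11R,14R,15R,16E,18E,20E)-11-(diethylboranyloxy)-6,10,14,16,20-pentamethyl-21-(2-methyl-1,3-oxazol-4-yl)-13-oxo-5-[(triethylsilyl)oxy]-15-{[tri(propan-2-yl)silyl]oxymethoxy}henicosa-2,7,9,16,18,20-hexaenoate (not isolated) | CC(/C=C/C=C(\C)[C@H](OCO[Si](C(C)C)(C(C)C)C(C)C)[C@@H](C)C(=O)C[C@@H](OB(CC)CC)/C(C)=C/C=C/[C@@H](C)[C@H](O[Si](CC)(CC)CC)C/C=C/C(=O)OC)=C\c1coc(C)n1 | intermediate
33 | methyl (2E,5R,6R,7E,9E,11R,13S,14S,15R,16E,18E,20E)-11,13-dihydroxy-6,10,14,16,20-pentamethyl-21-(2-methyl-1,3-oxazol-4-yl)-5-[(triethylsilyl)oxy]-15-{[tri(propan-2-yl)silyl]oxymethoxy}henicosa-2,7,9,16,18,20-hexaenoate | CC(/C=C/C=C(\C)[C@H](OCO[Si](C(C)C)(C(C)C)C(C)C)[C@@H](C)[C@@H](O)C[C@@H](O)/C(C)=C/C=C/[C@@H](C)[C@H](O[Si](CC)(CC)CC)C/C=C/C(=O)OC)=C\c1coc(C)n1 | intermediate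
34 | methyl (2E,5R,6R,7E,9E,11R,13S,14S,15R,16E,18E,20E)-5,11,13,15-tetrahydroxy-6,10,14,16,20-pentamethyl-21-(2-methyl-1,3-oxazol-4-yl)henicosa-2,7,9,16,18,20-hexaenoate (not isolated) | CC(/C=C/C=C(\C)[C@H](O)[C@@H](C)[C@@H](O)C[C@@H](O)/C(C)=C/C=C/[C@@H](C)[C@H](O)C/C=C/C(=O)OC)=C\c1coc(C)n1 | intermediate
35 | (2E,5R,6R,7E,9E,11R,13S,14S,15R,16E,18E,20E)-5,11,13,15-tetrahydroxy-6,10,14,16,20-pentamethyl-21-(2-methyl-1,3-oxazol-4-yl)henicosa-2,7,9,16,18,20-hexaenoic acid (CNP0256102.1) | CC(/C=C/C=C(\C)[C@H](O)[C@@H](C)[C@@H](O)C[C@@H](O)/C(C)=C/C=C/[C@@H](C)[C@H](O)C/C=C/C(=O)O)=C\c1coc(C)n1 | target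

**Step count and risks**

Total: 18 steps. Longest linear sequence: 11 steps (steps 1, 2, 4, 5, 6, 7, 8, 9, 16, 17, 18, from 1 to 35).

The three steps most likely to fail:

Step 2. The risks are attack of the stannyl anion at C2 instead of C6 of the 3-methyl salt and incomplete 2Z to 2E equilibration. Fallback: setting out from 2, aqueous KOH at −20 °C opens the ring with hydroxide instead of tin and gives potassium (1E,3E)-4-methyl-5-oxopenta-1,3-dien-1-olate F1, an anion that is the same whichever α-carbon is attacked. Ph3PBr2 in CH2Cl2 then replaces the less hindered enolate oxygen by bromine and gives (2E,4E)-5-bromo-2-methylpenta-2,4-dienal F2. (Bu3Sn)2 with Pd(PPh3)4 in toluene stannylates the C–Br bond, and the route is rejoined at 6.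

Step 4. The risks are incomplete trans-selectivity or double coupling at the gem-dibromide; step 5 depends on its outcome. Fallback: setting out from 8, n-BuLi (2 equiv, THF, −78 °C) gives lithium (2-methyl-1,3-oxazol-4-yl)acetylide F3, which MeI converts into 2-methyl-4-(prop-1-yn-1-yl)-1,3-oxazole F4. Hydrozirconation with Cp2Zr(H)Cl puts the metal on the methyl-bearing carbon and gives chlorobis(cyclopentadienyl)[(1E)-1-(2-methyl-1,3-oxazol-4-yl)prop-1-en-2-yl]zirconium F5, and iodine turns this into 4-[(1E)-2-iodoprop-1-en-1-yl]-2-methyl-1,3-oxazole F6. One Stille coupling of F6 with 6 (Pd2(dba)3, AsPh3, DMF, rt) then gives 10 directly, so that 9 and the methyl coupling are not needed.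

Step 16. The 1,5-anti induction by a silyloxymethyl ether rests on analogy with alkyl ethers and benzylidene acetals only. Fallback: setting out from 18, Me3SiOTf and Et3N give the enol ether (3R,4R,5E,7E,9E)-3,5,9-trimethyl-10-(2-methyl-1,3-oxazol-4-yl)-4-{[tri(propan-2-yl)silyl]oxymethoxy}-2-[(trimethylsilyl)oxy]deca-1,5,7,9-tetraene F7. SiCl4 with a chiral bisphosphoramide Lewis-base catalyst (the antipode that directs attack to the Re face of 28) adds F7 to 28 in a catalyst-controlled Mukaiyama aldol and gives the C11 trichlorosilyl ether of the aldol adduct F8. Aqueous NaHCO3 hydrolyses F8 and the route is rejoined at 31; here the catalyst, not the C15 ether, sets C11.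

**Further compounds**
F1 | step 2 | potassium (1E,3E)-4-methyl-5-oxopenta-1,3-dien-1-olate | [K+].[O-]/C=C/C=C(C)/C=O
F2 | step 2 | (2E,4E)-5-bromo-2-methylpenta-2,4-dienal | O=C/C(C)=C/C=C/Br
F3 | step 4 | lithium (2-methyl-1,3-oxazol-4-yl)acetylide | [Li]C#Cc1coc(C)n1
F4 | step 4 | 2-methyl-4-(prop-1-yn-1-yl)-1,3-oxazole | CC#Cc1coc(C)n1
F5 | step 4 | chlorobis(cyclopentadienyl)[(1E)-1-(2-methyl-1,3-oxazol-4-yl)prop-1-en-2-yl]zirconium | C/C(=C\c1coc(C)n1)[Zr](Cl)(C1C=CC=C1)C1C=CC=C1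
F6 | step 4 | 4-[(1E)-2-iodoprop-1-en-1-yl]-2-methyl-1,3-oxazole | I/C(C)=C/c1coc(C)n1
F7 | step 16 | (3R,4R,5E,7E,9E)-3,5,9-trimethyl-10-(2-methyl-1,3-oxazol-4-yl)-4-{[tri(propan-2-yl)silyl]oxymethoxy}-2-[(trimethylsilyl)oxy]deca-1,5,7,9-tetraene | CC(/C=C/C=C(\C)[C@H](OCO[Si](C(C)C)(C(C)C)C(C)C)[C@@H](C)C(=C)O[Si](C)(C)C)=C\c1coc(C)n1
F8 | step 16 | methyl (2E,5R,6R,7E,9E,11R,14R,15R,16E,18E,20E)-6,10,14,16,20-pentamethyl-21-(2-methyl-1,3-oxazol-4-yl)-13-oxo-11-[(trichlorosilyl)oxy]-5-[(triethylsilyl)oxy]-15-{[tri(propan-2-yl)silyl]oxymethoxy}henicosa-2,7,9,16,18,20-hexaenoate | CC(/C=C/C=C(\C)[C@H](OCO[Si](C(C)C)(C(C)C)C(C)C)[C@@H](C)C(=O)C[C@@H](O[Si](Cl)(Cl)Cl)/C(C)=C/C=C/[C@@H](C)[C@H](O[Si](CC)(CC)CC)C/C=C/C(=O)OC)=C\c1coc(C)n1
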